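## Retrosynthetic overview

1. The target 26 is the diacetate of diol 25. The C7=C8(CH3) olefin comes from a C8 ketone (kinetic enol triflate, then Negishi methylation), and C9–H is set last by decarboxylative protonation of a C9 allyl ester.
2. Ring B is closed at C9–C10 by a SnCl4 cation–olefin cyclization of a monocyclic α-alkyl β-keto ester; the C2 silyloxy stereocentre relays C5 and C10 in that one event.
3. C9–C11 and C6–C7 are disconnected in one operation. The enabling feature is that ring-B atoms C7–C8–C9, with the olefinic, methyl-bearing C8 raised to a ketone and a removable carboxylate on C9 (the carbon flanked by exocyclic C11), are an acetoacetate. Its dianion is alkylated first at C7 by a ring-A allylic bromide (C6) and then at C9 by the C11–C15 iodide.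
4. Fragments: ring A with C2 from (4R,6R)-actinol after Mitsunobu inversion; the side chain with C13 from (S)-citronellol; allyl acetoacetate as the three-carbon linchpin.
5. Ring order: ring A is bought; ring B is formed in step 12.

Key step: step 11

Remark: labdane numbering is used throughout (C1–C10 decalin, C11–C15 chain, C16 on C13, C17 on C8). The C6 centre of 3 and 4 may scramble under the basic conditions of step 2; this does not matter, because that carbon becomes sp2 in step 4.

## Route

Step 1
Reactants: 1 (4R,6R)-4-hydroxy-2,2,6-trimethylcyclohexan-1-one (actinol)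
Product: 2 (4S,6R)-4-(4-nitrobenzoyloxy)-2,2,6-trimethylcyclohexan-1-one
Conditions: 4-O2NC6H4CO2H, PPh3, DIAD, THF, 0 °C → rt
Reagents that add atoms: 4-nitrobenzoic acid, O=C(O)c1ccc(cc1)[N+](=O)[O-]
Why: Mitsunobu esterification displaces the activated C4 oxygen with SN2 inversion, turning the bought (4R) carbinol into the (4S) configuration that becomes C2 of the target; the hydroxyl is γ to the ketone, so no conjugate elimination pathway is open.

Step 2
Reactants: 2 (4S,6R)-4-(4-nitrobenzoyloxy)-2,2,6-trimethylcyclohexan-1-one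
Product: 3 (4S,6R)-4-hydroxy-2,2,6-trimethylcyclohexan-1-one
Conditions: K2CO3 (cat.), MeOH, rt
Reagents that add atoms: none
Why: base-catalysed transesterification of the activated aryl ester to methanol frees the inverted alcohol without touching the C4 configuration.

Step 3
Reactants: 3 (4S,6R)-4-hydroxy-2,2,6-trimethylcyclohexan-1-one
Product: 4 (4S,6R)-4-[(tert-butyldiphenylsilyl)oxy]-2,2,6-trimethylcyclohexan-1-one
Conditions: TBDPSCl, imidazole, DMF, rt
Reagents that add atoms: tert-butyldiphenylsilyl chloride, CC(C)(C)[Si](Cl)(c1ccccc1)c1ccccc1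
Why: standard silylation of a secondary alcohol; the TBDPS ether is chosen because it has to survive the strong bases and the SnCl4 step that follow and cannot act as a neighbouring group.

Step 4
Reactants: 4 (4S,6R)-4-[(tert-butyldiphenylsilyl)oxy]-2,2,6-trimethylcyclohexan-1-one
Product: 6 (S)-4-[(tert-butyldiphenylsilyl)oxy]-2,6,6-trimethylcyclohex-1-en-1-yl trifluoromethanesulfonate, via lithium enolate 5 (not isolated)
Conditions: LDA, THF, −78 → 0 °C; PhNTf2, 0 °C → rt
Reagents that add atoms: N-phenylbis(trifluoromethanesulfonimide), O=S(=O)(N(c1ccccc1)S(=O)(=O)C(F)(F)F)C(F)(F)F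
Why: the ketone has a single enolizable position (C2 is quaternary), so deprotonation gives one enolate whatever the C6 configuration, and O-sulfonylation gives the tetrasubstituted enol triflate (enol triflate formation).

Step 5
Reactants: 6 (S)-4-[(tert-butyldiphenylsilyl)oxy]-2,6,6-trimethylcyclohex-1-en-1-yl trifluoromethanesulfonate
Product: 7 methyl (S)-4-[(tert-butyldiphenylsilyl)oxy]-2,6,6-trimethylcyclohex-1-ene-1-carboxylate
Conditions: Pd(OAc)2 (cat.), dppf, CO (1 atm), MeOH, Et3N, DMF, 70 °C
Reagents that add atoms: carbon monoxide, [C-]#[O+]; methanol, CO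
Why: palladium-catalysed alkoxycarbonylation of a vinyl triflate (oxidative addition, CO insertion, methanolysis) introduces C6 on the ring-A carbon that becomes C5.

Step 6
Reactants: 7 methyl (S)-4-[(tert-butyldiphenylsilyl)oxy]-2,6,6-trimethylcyclohex-1-ene-1-carboxylate
Product: 8 {(S)-4-[(tert-butyldiphenylsilyl)oxy]-2,6,6-trimethylcyclohex-1-en-1-yl}methanol
Conditions: DIBAL-H, CH2Cl2, −78 → 0 °C
Reagents that add atoms: none
Why: DIBAL-H reduces the twisted, non-planar unsaturated ester by 1,2-addition to the allylic alcohol, and the silyl ether is inert.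

Step 7
Reactants: 8 {(S)-4-[(tert-butyldiphenylsilyl)oxy]-2,6,6-trimethylcyclohex-1-en-1-yl}methanol
Product: 9 (S)-{[4-(bromomethyl)-3,5,5-trimethylcyclohex-3-en-1-yl]oxy}(tert-butyl)diphenylsilane
Conditions: CBr4, PPh3, CH2Cl2, 0 °C; used directly
Reagents that add atoms: carbon tetrabromide, BrC(Br)(Br)Br
Why: Appel bromination of the primary allylic alcohol under neutral conditions keeps the silyl ether and limits ionization of the allylic system.

Step 8
Reactants: 10 (S)-citronellol, (S)-3,7-dimethyloct-6-en-1-ol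
Product: 11 (S)-tert-butyl[(3,7-dimethyloct-6-en-1-yl)oxy]diphenylsilane
Conditions: TBDPSCl, imidazole, DMF, rt
Reagents that add atoms: tert-butyldiphenylsilyl chloride, CC(C)(C)[Si](Cl)(c1ccccc1)c1ccccc1
Why: standard silylation of the primary alcohol, using the same group as on ring A so that one deprotection serves both at the end; the bought stereocentre (the future C13) is untouched.

Step 9
Reactants: 11 (S)-tert-butyl[(3,7-dimethyloct-6-en-1-yl)oxy]diphenylsilane
Product: 12 (S)-6-[(tert-butyldiphenylsilyl)oxy]-4-methylhexanoic acid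
Conditions: RuCl3·xH2O (cat.), NaIO4, CCl4/MeCN/H2O, rt
Reagents that add atoms: sodium periodate, [Na+].[O-]I(=O)(=O)=O; water, O
Why: RuO4-mediated oxidative cleavage of the trisubstituted olefin gives the carboxylic acid directly, with acetone as the other fragment; the stereocentre is remote and the silyl ether is stable.

Step 10
Reactants: 12 (S)-6-[(tert-butyldiphenylsilyl)oxy]-4-methylhexanoic acid
Product: 14 (R)-tert-butyl[(5-iodo-3-methylpentyl)oxy]diphenylsilane, via acyl hypoiodite 13 (not isolated)
Conditions: PhI(OAc)2, I2, hν (tungsten lamp), cyclohexane, reflux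
Reagents that add atoms: iodine, II
Why: hypervalent-iodine iododecarboxylation (Hunsdiecker-type): the acyl hypoiodite fragments to a primary radical that is trapped by iodine, which shortens the chain by one carbon to the five-carbon C11–C15 unit; the descriptor changes to R only through CIP priorities.

Step 11
Reactants: 15 allyl acetoacetate (allyl 3-oxobutanoate); 9 (S)-{[4-(bromomethyl)-3,5,5-trimethylcyclohex-3-en-1-yl]oxy}(tert-butyl)diphenylsilane; 14 (R)-tert-butyl[(5-iodo-3-methylpentyl)oxy]diphenylsilane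
Product: 18 allyl 2-{(S)-5-[(tert-butyldiphenylsilyl)oxy]-3-methylpentyl}-3-oxo-5-{(S)-4-[(tert-butyldiphenylsilyl)oxy]-2,6,6-trimethylcyclohex-1-en-1-yl}pentanoate (both C9 epimers), via acetoacetate dianion 16 (not isolated), via sodium enolate 17 (not isolated)
Conditions: NaH, THF, 0 °C; n-BuLi, −10 °C; 9, −78 → 0 °C; then 14, DMPU, 0 → 45 °C
Reagents that add atoms: none
Why: Sequential deprotonation (NaH, then n-BuLi) turns 15 into dianion 16, whose terminal carbon (C7) is by far the most nucleophilic site and displaces the primary allylic bromide of 9 by SN2 to form C6–C7; the enolate 17 that remains is then C-alkylated at C9 by the unactivated primary iodide 14 once DMPU is added and the mixture is warmed, which forms the C9–C11 bond and unites all three components. The closest known reaction type is the γ-alkylation of acetoacetate dianions followed by acetoacetic-ester α-alkylation of the surviving monoanion in the same flask. No ring is closed in this step; ring B is closed from its product in step 12. The only new stereocentre, C9, forms as an inconsequential epimer mixture, because it is enolized in step 12 and finally fixed by protonation in step 13, while C2 and C13 are spectators. The selectivity needed is γ before α and C before O: the first is secured by the large basicity difference between the two carbanionic sites and by adding one equivalent of the allylic bromide first, the second by the soft iodide in THF/DMPU with alkali counter-ions.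

Step 12
Reactants: 18 allyl 2-{(S)-5-[(tert-butyldiphenylsilyl)oxy]-3-methylpentyl}-3-oxo-5-{(S)-4-[(tert-butyldiphenylsilyl)oxy]-2,6,6-trimethylcyclohex-1-en-1-yl}pentanoate
Product: 19 allyl 7-[(tert-butyldiphenylsilyl)oxy]-1-{(S)-5-[(tert-butyldiphenylsilyl)oxy]-3-methylpentyl}-5,5,8a-trimethyl-2-oxo-trans-decahydronaphthalene-1-carboxylate (labdane numbering: 2R; 5R; 9S; 10R; ester on C9 cis to the C10 methyl)
Conditions: SnCl4, CH2Cl2, −20 → 0 °C
Reagents that add atoms: none
Why: SnCl4-promoted β-keto-ester-terminated cation–olefin cyclization: protonation of C5=C10 at C5 is followed by attack of the tin-chelated enol carbon C9 on the C10 cation through a chair-like transition state with the C5–C6 bond and the C2 silyloxy group equatorial, which should give the trans ring fusion and the C10 methyl anti to the C2 oxygen, the reversible protonation letting the substrate funnel through the cation that avoids a 1,3-diaxial OSi/CH3 contact; C9 becomes quaternary with the ester equatorial, a configuration that is erased in step 13.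

Step 13
Reactants: 19 allyl 7-[(tert-butyldiphenylsilyl)oxy]-1-{(S)-5-[(tert-butyldiphenylsilyl)oxy]-3-methylpentyl}-5,5,8a-trimethyl-2-oxo-trans-decahydronaphthalene-1-carboxylate
Product: 21 7-[(tert-butyldiphenylsilyl)oxy]-1-{(S)-5-[(tert-butyldiphenylsilyl)oxy]-3-methylpentyl}-5,5,8a-trimethyl-trans-octahydronaphthalen-2(1H)-one (labdane numbering: 2R; 5R; 9S; 10R; side chain on C9 equatorial and cis to the C10 methyl), via β-keto acid 20 (not isolated)
Conditions: Pd(PPh3)4 (cat.), morpholine, THF, rt; then 60 °C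
Reagents that add atoms: none
Why: Pd(0)-catalysed deallylation (allyl transfer to morpholine) gives the β-keto acid, which decarboxylates on warming; the resulting C8=C9 enol should be protonated axially on the face anti to the C10 methyl, placing the side chain equatorial as in the target, which is also expected to be the more stable epimer.

Step 14
Reactants: 21 7-[(tert-butyldiphenylsilyl)oxy]-1-{(S)-5-[(tert-butyldiphenylsilyl)oxy]-3-methylpentyl}-5,5,8a-trimethyl-trans-octahydronaphthalen-2(1H)-one
Product: 23 7-[(tert-butyldiphenylsilyl)oxy]-1-{(S)-5-[(tert-butyldiphenylsilyl)oxy]-3-methylpentyl}-5,5,8a-trimethyl-1,4,4a,5,6,7,8,8a-octahydronaphthalen-2-yl trifluoromethanesulfonate (C7=C8 enol triflate in labdane numbering), via potassium enolate 22 (not isolated)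
Conditions: KHMDS, THF, −78 °C; PhNTf2, −78 → 0 °C
Reagents that add atoms: N-phenylbis(trifluoromethanesulfonimide), O=S(=O)(N(c1ccccc1)S(=O)(=O)C(F)(F)F)C(F)(F)F
Why: kinetic deprotonation occurs at the C7 methylene and not at the hindered tertiary C9–H next to the quaternary C10, so O-triflation should give the Δ7 enol triflate regioselectively and leave the C9 configuration untouched (enol triflate formation).

Step 15
Reactants: 23 the C7=C8 enol triflate
Product: 24 (2R,5R,9R,10R,13S)-2,15-bis[(tert-butyldiphenylsilyl)oxy]labd-7-ene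
Conditions: MeZnCl, Pd(PPh3)4 (cat.), THF, 50 °C
Reagents that add atoms: methylzinc chloride, C[Zn]Cl
Why: Negishi coupling replaces the triflate by the C17 methyl group with the double bond fixed at C7=C8; a methyl group offers no β-hydride pathway.

Step 16
Reactants: 24 (2R,5R,9R,10R,13S)-2,15-bis[(tert-butyldiphenylsilyl)oxy]labd-7-ene
Product: 25 (2R,5R,9R,10R,13S)-labd-7-ene-2,15-diol
Conditions: TBAF, THF, rt → 50 °C
Reagents that add atoms: none
Why: fluoride-induced desilylation frees both hydroxyls; the trisubstituted olefin and all stereocentres are inert.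

Step 17
Reactants: 25 (2R,5R,9R,10R,13S)-labd-7-ene-2,15-diol
Product: 26 (2R,5R,9R,10R,13S)-labd-7-ene-2,15-diyl diacetate (CNP0220683.1)
Conditions: Ac2O, pyridine, DMAP (cat.), CH2Cl2, rt
Reagents that add atoms: acetic anhydride, CC(=O)OC(C)=O
Why: DMAP-catalysed acylation of the primary and the unhindered equatorial secondary hydroxyl proceeds with retention at C2.

## Compound list

1 | (4R,6R)-4-hydroxy-2,2,6-trimethylcyclohexan-1-one (actinol) | O=C1[C@H](C)C[C@@H](O)CC1(C)C | starting material
2 | (4S,6R)-4-(4-nitrobenzoyloxy)-2,2,6-trimethylcyclohexan-1-one | O=C1[C@H](C)C[C@H](OC(=O)c2ccc(cc2)[N+](=O)[O-])CC1(C)C | intermediate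
3 | (4S,6R)-4-hydroxy-2,2,6-trimethylcyclohexan-1-one | O=C1[C@H](C)C[C@H](O)CC1(C)C | intermediate
4 | (4S,6R)-4-[(tert-butyldiphenylsilyl)oxy]-2,2,6-trimethylcyclohexan-1-one | O=C1[C@H](C)C[C@H](O[Si](c2ccccc2)(c2ccccc2)C(C)(C)C)CC1(C)C | intermediate
5 | lithium (S)-4-[(tert-butyldiphenylsilyl)oxy]-2,6,6-trimethylcyclohex-1-en-1-olate | [Li+].[O-]C1=C(C)C[C@H](O[Si](c2ccccc2)(c2ccccc2)C(C)(C)C)CC1(C)C | intermediate
6 | (S)-4-[(tert-butyldiphenylsilyl)oxy]-2,6,6-trimethylcyclohex-1-en-1-yl trifluoromethanesulfonate | FC(F)(F)S(=O)(=O)OC1=C(C)C[C@H](O[Si](c2ccccc2)(c2ccccc2)C(C)(C)C)CC1(C)C | intermediate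
7 | methyl (S)-4-[(tert-butyldiphenylsilyl)oxy]-2,6,6-trimethylcyclohex-1-ene-1-carboxylate | COC(=O)C1=C(C)C[C@H](O[Si](c2ccccc2)(c2ccccc2)C(C)(C)C)CC1(C)C | intermediate
8 | {(S)-4-[(tert-butyldiphenylsilyl)oxy]-2,6,6-trimethylcyclohex-1-en-1-yl}methanol | OCC1=C(C)C[C@H](O[Si](c2ccccc2)(c2ccccc2)C(C)(C)C)CC1(C)C | intermediate
9 | (S)-{[4-(bromomethyl)-3,5,5-trimethylcyclohex-3-en-1-yl]oxy}(tert-butyl)diphenylsilane | BrCC1=C(C)C[C@H](O[Si](c2ccccc2)(c2ccccc2)C(C)(C)C)CC1(C)C | intermediate
10 | (S)-citronellol, (S)-3,7-dimethyloct-6-en-1-ol | OCC[C@@H](C)CCC=C(C)C | starting material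
11 | (S)-tert-butyl[(3,7-dimethyloct-6-en-1-yl)oxy]diphenylsilane | CC(C)(C)[Si](c1ccccc1)(c1ccccc1)OCC[C@@H](C)CCC=C(C)C | intermediate
12 | (S)-6-[(tert-butyldiphenylsilyl)oxy]-4-methylhexanoic acid | CC(C)(C)[Si](c1ccccc1)(c1ccccc1)OCC[C@@H](C)CCC(=O)O | intermediate
13 | (S)-6-[(tert-butyldiphenylsilyl)oxy]-4-methylhexanoyl hypoiodite | CC(C)(C)[Si](c1ccccc1)(c1ccccc1)OCC[C@@H](C)CCC(=O)OI | intermediate
14 | (R)-tert-butyl[(5-iodo-3-methylpentyl)oxy]diphenylsilane | CC(C)(C)[Si](c1ccccc1)(c1ccccc1)OCC[C@@H](C)CCI | intermediate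
15 | allyl acetoacetate (allyl 3-oxobutanoate) | C=CCOC(=O)CC(C)=O | starting material
16 | dianion of allyl acetoacetate (sodium lithium salt) | [Na+].[Li+].C=C([O-])C=C([O-])OCC=C | intermediate
17 | sodium enolate of allyl 3-oxo-5-{(S)-4-[(tert-butyldiphenylsilyl)oxy]-2,6,6-trimethylcyclohex-1-en-1-yl}pentanoate | [Na+].C=CCOC(=O)C=C([O-])CCC1=C(C)C[C@H](O[Si](c2ccccc2)(c2ccccc2)C(C)(C)C)CC1(C)C | intermediate
18 | allyl 2-{(S)-5-[(tert-butyldiphenylsilyl)oxy]-3-methylpentyl}-3-oxo-5-{(S)-4-[(tert-butyldiphenylsilyl)oxy]-2,6,6-trimethylcyclohex-1-en-1-yl}pentanoate (C9 epimers) | CC(C)(C)[Si](c1ccccc1)(c1ccccc1)OCC[C@@H](C)CCC(C(=O)OCC=C)C(=O)CCC1=C(C)C[C@H](O[Si](c2ccccc2)(c2ccccc2)C(C)(C)C)CC1(C)C | intermediate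
19 | allyl 7-[(tert-butyldiphenylsilyl)oxy]-1-{(S)-5-[(tert-butyldiphenylsilyl)oxy]-3-methylpentyl}-5,5,8a-trimethyl-2-oxo-trans-decahydronaphthalene-1-carboxylate (labdane 2R; 5R; 9S; 10R) | CC(C)(C)[Si](c1ccccc1)(c1ccccc1)OCC[C@@H](C)CC[C@@]1(C(=O)OCC=C)C(=O)CC[C@@H]2C(C)(C)C[C@@H](O[Si](c3ccccc3)(c3ccccc3)C(C)(C)C)C[C@@]12C | intermediate
20 | the corresponding β-keto acid (1-carboxylic acid of 19) | CC(C)(C)[Si](c1ccccc1)(c1ccccc1)OCC[C@@H](C)CC[C@@]1(C(=O)O)C(=O)CC[C@@H]2C(C)(C)C[C@@H](O[Si](c3ccccc3)(c3ccccc3)C(C)(C)C)C[C@@]12C | intermediate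
21 | 7-[(tert-butyldiphenylsilyl)oxy]-1-{(S)-5-[(tert-butyldiphenylsilyl)oxy]-3-methylpentyl}-5,5,8a-trimethyl-trans-octahydronaphthalen-2(1H)-one (labdane 2R; 5R; 9S; 10R) | CC(C)(C)[Si](c1ccccc1)(c1ccccc1)OCC[C@@H](C)CC[C@@H]1C(=O)CC[C@@H]2C(C)(C)C[C@@H](O[Si](c3ccccc3)(c3ccccc3)C(C)(C)C)C[C@@]12C | intermediate
22 | potassium C7=C8 enolate of 21 | [K+].CC(C)(C)[Si](c1ccccc1)(c1ccccc1)OCC[C@@H](C)CC[C@@H]1C([O-])=CC[C@@H]2C(C)(C)C[C@@H](O[Si](c3ccccc3)(c3ccccc3)C(C)(C)C)C[C@@]12C | intermediate
23 | C7=C8 enol triflate of 21 | CC(C)(C)[Si](c1ccccc1)(c1ccccc1)OCC[C@@H](C)CC[C@@H]1C(OS(=O)(=O)C(F)(F)F)=CC[C@@H]2C(C)(C)C[C@@H](O[Si](c3ccccc3)(c3ccccc3)C(C)(C)C)C[C@@]12C | intermediate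
24 | (2R,5R,9R,10R,13S)-2,15-bis[(tert-butyldiphenylsilyl)oxy]labd-7-ene | CC(C)(C)[Si](c1ccccc1)(c1ccccc1)OCC[C@@H](C)CC[C@@H]1C(C)=CC[C@@H]2C(C)(C)C[C@@H](O[Si](c3ccccc3)(c3ccccc3)C(C)(C)C)C[C@@]12C | intermediate
25 | (2R,5R,9R,10R,13S)-labd-7-ene-2,15-diol | OCC[C@@H](C)CC[C@@H]1C(C)=CC[C@@H]2C(C)(C)C[C@@H](O)C[C@@]12C | intermediate
26 | (2R,5R,9R,10R,13S)-labd-7-ene-2,15-diyl diacetate (CNP0220683.1) | CC(=O)OCC[C@@H](C)CC[C@@H]1C(C)=CC[C@@H]2C(C)(C)C[C@@H](OC(C)=O)C[C@@]12C | target

## Step count and risks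

Total step count: 17. Longest linear sequence: 14 steps (steps 1–7 and 11–17); the side-chain branch (steps 8–10) has 3 steps.

**Step 12.** The ring closure has to join a fully substituted enol carbon (C9) to the tertiary C10 cation. It may be outrun by O-capture of the cation to a cyclic enol ether, by proton loss to isomeric ring-A olefins, or by slow enolization of the α-substituted keto ester, and the facial relay from C2 may erode if the closure becomes late and unselective. The fallback reverses the order of ring closure and fragment union. It sets out from 9: dianion 16 is alkylated with 9 alone and quenched to give allyl 3-oxo-5-{(S)-4-[(tert-butyldiphenylsilyl)oxy]-2,6,6-trimethylcyclohex-1-en-1-yl}pentanoate F1. This α-unsubstituted β-keto ester belongs to the substrate class with direct precedent for the SnCl4 closure and should give the trans-fused bicyclic β-keto ester with C9–H, allyl 7-[(tert-butyldiphenylsilyl)oxy]-5,5,8a-trimethyl-2-oxo-trans-decahydronaphthalene-1-carboxylate F2. C-alkylation of F2 with iodide 14 (Cs2CO3, DMF, 50 °C), on the face anti to the C10 methyl, comes back to the route at 19.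

**Step 11.** The second alkylation in the same flask may stall or be diverted: the enolate may transfer a proton to the product, O-alkylate, or react with residual allylic bromide, and the labile bromide may ionize before it is consumed. The fallback makes the two bonds in the opposite order and in separate operations. It sets out from 15, which is mono-alkylated at C9 with 14 (K2CO3, acetone, reflux) to give allyl 2-{(S)-5-[(tert-butyldiphenylsilyl)oxy]-3-methylpentyl}-3-oxobutanoate F3. Double deprotonation (LDA, 2 equiv, THF, −78 → 0 °C) gives its dilithium dianion F4, which is alkylated at the terminal carbon with 9 and comes back to the route at 18.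

**Step 5.** Oxidative addition and CO insertion at the tetrasubstituted enol triflate, flanked by a quaternary carbon and a methyl group, may be slow, so that reduction or hydrolysis of the triflate takes over. The fallback replaces the triflate and carbonylation by a vinyl anion. It sets out from 4, which is condensed with 2,4,6-triisopropylbenzenesulfonyl hydrazide to the 2,4,6-triisopropylbenzenesulfonyl hydrazone of 4, F5. A Shapiro reaction (n-BuLi, 2.2 equiv, THF, −78 → 0 °C; only one α-C–H is available) gives (S)-4-[(tert-butyldiphenylsilyl)oxy]-2,6,6-trimethylcyclohex-1-en-1-yllithium F6, which is trapped with paraformaldehyde and comes back to the route at 8, bypassing 6 and 7.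

Further compounds
F1 | step 12 | allyl 3-oxo-5-{(S)-4-[(tert-butyldiphenylsilyl)oxy]-2,6,6-trimethylcyclohex-1-en-1-yl}pentanoate | C=CCOC(=O)CC(=O)CCC1=C(C)C[C@H](O[Si](c2ccccc2)(c2ccccc2)C(C)(C)C)CC1(C)C
F2 | step 12 | allyl 7-[(tert-butyldiphenylsilyl)oxy]-5,5,8a-trimethyl-2-oxo-trans-decahydronaphthalene-1-carboxylate (labdane 2R; 5R; 9S; 10R) | C=CCOC(=O)[C@@H]1C(=O)CC[C@@H]2C(C)(C)C[C@@H](O[Si](c3ccccc3)(c3ccccc3)C(C)(C)C)C[C@@]12C
F3 | step 11 | allyl 2-{(S)-5-[(tert-butyldiphenylsilyl)oxy]-3-methylpentyl}-3-oxobutanoate | C=CCOC(=O)C(CC[C@H](C)CCO[Si](c1ccccc1)(c1ccccc1)C(C)(C)C)C(C)=O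
F4 | step 11 | dilithium dianion of F3 | [Li+].[Li+].C=C([O-])C(CC[C@H](C)CCO[Si](c1ccccc1)(c1ccccc1)C(C)(C)C)=C([O-])OCC=C
F5 | step 5 | 2,4,6-triisopropylbenzenesulfonyl hydrazone of 4 | CC(C)c1cc(C(C)C)c(S(=O)(=O)NN=C2[C@H](C)C[C@H](O[Si](c3ccccc3)(c3ccccc3)C(C)(C)C)CC2(C)C)c(C(C)C)c1
F6 | step 5 | (S)-4-[(tert-butyldiphenylsilyl)oxy]-2,6,6-trimethylcyclohex-1-en-1-yllithium | [Li]C1=C(C)C[C@H](O[Si](c2ccccc2)(c2ccccc2)C(C)(C)C)CC1(C)C
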